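## Structural features

The target 19 is a 2,3,4-trisubstituted tetrahydrofuran (ring numbered O1, C2, C3, C4, C5) of the lariciresinol type. C2 carries a 3,4,5-trimethoxyphenyl ring directly, C3 a hydroxymethyl group, C4 a 3-hydroxy-4,5-dimethoxybenzyl group, and C5 is an unsubstituted methylene. The three stereocentres are contiguous, (2R,3S,4S), with aryl and hydroxymethyl trans across C2–C3 and hydroxymethyl and benzyl cis across C3–C4. The O1–C2 bond is a benzylic ether on an electron-rich ring: it ionises in acid, which allows epimerisation at C2 and Friedel–Crafts closure of C2 onto the neighbouring benzyl ring, and it is cleaved by hydrogenolysis. The phenol, meta to its benzylic carbon, is acidic and oxidisable and must be masked whenever carbanions, hydrides or oxidants are present. The real difficulty is the absolute and relative control of the adjacent C3 and C4 centres, made harder because the two aryl groups differ in a single O-substituent and must therefore enter as chemically distinct fragments. The key step exploits the fact that C2 bears both oxygen and an aryl ring and can be raised to an aroyl carbon, while C3 and C4 are the β and α carbons of a butenolide whose carbonyl carbon is C5 and whose γ carbon is the hydroxymethyl carbon. With that γ carbon as a removable acetal stereocentre, C2–C3 is made by acyl-anion conjugate addition and the C4–benzyl bond by enolate alkylation. The trans lactone becomes the cis-3,4 tetrahydrofuran once the ring oxygen is re-attached at C2.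

## Logic of the disconnections

19 ⇒ 18. The phenolic O–H is exchanged for an O–Si bond. The phenol must be inert to the carbanion, the enolate and the hydride used earlier. A benzyl ether is excluded because its hydrogenolysis would also break O1–C2, and a bulky silyl ether keeps the benzyl ring less nucleophilic than a free phenol during the acid step. The skeleton is not simplified; the forward step only needs a fluoride cleavage that leaves the benzylic ether alone.

18 ⇒ 17. The O1–C2 bond is cut. It is the one ring bond that forms reversibly through a stabilised benzylic cation, so C2 need not be controlled earlier and both C2 epimers of 17 are usable. The ring and one stereocentre disappear, leaving an acyclic triol with two adjacent stereocentres. The forward step must ionise only the benzylic hydroxyl, must close through the C5 oxygen (the other primary hydroxyl could only give a four-membered ring), and must be stopped before the cation reaches the benzyl ring.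

17 ⇒ 16. No skeletal bond is cut; three carbons are raised in oxidation level. C2 becomes a ketone, C5 a lactone carbonyl, and the hydroxymethyl carbon an acetal carbon bound to the lactone oxygen and to the oxygen of 4. This reveals a γ-butyrolactone in which C4 and C3 (target numbering) are the α and β ring carbons, trans to each other, next to a stereodefined acetal carbon. The two stereocentres now sit in a rigid ring and trace back to one controlling centre. The forward step is an exhaustive hydride reduction that must outrun enolisation of the carbon between ketone and acetal; it releases 4 for recovery.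

16 ⇒ 15. The C=O bond at C2 is replaced by the two C–S bonds of a dithiane, the form in which C2 can have acted as a nucleophile. The forward unmasking must not be basic (the adjacent stereocentre) and must spare two electron-rich arenes, the silyl ether and the acyl acetal.

15 ⇒ 6 + 8 + 12. Two bonds are cut at once: C2–C3 and the bond from C4 to its benzylic methylene. They flank the alkene of 6: the β carbon accepts the acyl-anion equivalent derived from 8, and the α carbon, as the enolate, accepts 12. This gives maximal convergence, three fragments of similar size, and two stereocentres from one. The forward step must give conjugate rather than carbonyl addition, attack anti to the acetal substituent, and C-alkylation anti to the new substituent in the same flask.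

6 ⇒ 3 + 4, and 3 ⇒ 1. The exocyclic acetal C–O bond is cut to give 3 and 4; 3 comes from 1 by oxidative excision of the formyl carbon. The acetal forms under equilibrating acid, so the wanted epimer can be removed by crystallisation and the rest recycled. The enantiomer of the auxiliary is chosen to fit the (3S,4S) series. The forward step must deliver 6 as a single epimer by crystallisation.

8 ⇒ 7. The two C–S bonds are cut, which is a routine thioacetalisation of the aldehyde.

12 ⇒ 11 ⇒ 10 ⇒ 9. The C–Br bond is traced to C–OH, this to the aldehyde, and the O–Si bond to the free phenol. Silylating first keeps the phenol masked through reduction and bromination, and the bromide, the least stable compound of the branch, is made last.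

## Other disconnections considered

Alternative 1: The cut runs through C2–C3 and C4–C5, removing a C2–O1–C5 carbonyl ylide from a sacrificial γ-aryl butenolide.
- Forward step: CsF would desilylate the α-chloro silylmethyl ether A3, and the resulting carbonyl ylide would add across the alkene of the enantiopure butenolide A2 anti to its aryl group, giving the cis-fused furofuranone A1. Hydrogenolysis (H2, Pd/C) of the lactone benzylic C–O bond, which also frees the phenol, and reduction of the carboxyl group would then lead to 19.
- In favour: the tetrahydrofuran ring, two C–C bonds and all three ring stereocentres arise in one step, which is more than step 7 builds (no ring, two stereocentres); on this count the alternative is the better plan. The cis-3,4 relation is enforced by the cis ring fusion of a suprafacial cycloaddition, which is at least the equal of the double anti induction of the chosen plan. No benzylic cation is needed at the end, which is better than step 10.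
- Against: the ylide is unsymmetrical, so the step needs regiocontrol (aryl-bearing terminus to the α carbon) and exo control at C2 that the substrate does not obviously impose. A2 has an acidic benzylic γ-hydrogen and is prone to racemise under basic fluoride. A2 needs its own asymmetric synthesis and A3 is a moisture-sensitive chloro ether. The final hydrogenolysis must distinguish the lactone benzylic C–O bond from the O1–C2 bond, which is benzylic on a similarly electron-rich ring.
- Comparison: step economy should be about equal, since A2 and A3 each take several steps and two steps follow the cycloaddition. Mechanistically the alternative trades a stepwise ionic sequence for a concerted step whose regiochemistry and enantiomeric integrity are the uncertain points. The chosen plan is preferred for reliability, not for elegance.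

Alternative 2: The cut is the C3–C4 bond (with the benzylic C–H of the C4 side chain), leading back to the epoxy cinnamyl ether A5, in which O1, C2 and C5 are already joined.
- Forward step: Cp2TiCl (trivalent titanium, generated from Cp2TiCl2 and Zn dust) would open the epoxide homolytically to the C3 radical, which cyclises 5-exo onto the cinnamyl alkene. The benzylic radical is reduced by a second equivalent and protonated, giving the silyl ether A4; fluoride would then give 19.
- In favour: ring closure, the C3–C4 bond and two stereocentres come in one step. The hydroxymethyl group appears at the right oxidation level without any hydride step. The epoxide configuration is irrelevant because the radical is planar. No cation is formed at C2. The route would be shorter; on step and redox economy the alternative is the better plan.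
- Against: C3 and C4 are set only by the conformational preference of a radical transition state. The 2,3-trans relation (aryl pseudo-equatorial) should be dependable, and there it is the equal of step 10. The 3,4-cis relation is less certain, and a C4 epimer would be hard to remove. The absolute configuration rests entirely on the C2 ether stereocentre of A5, which calls for a separate enantioselective addition to 7 or a resolution that discards half the material. Titanium is used in stoichiometric amount.
- Comparison: the chosen plan sets C3 and C4 in a rigid ring under the control of a crystalline, recoverable auxiliary and leaves C2, the centre that can equilibrate, to the end. It is longer but more secure on configuration.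

Alternative 3: The cut is O1–C2, as in step 10, but made at a C–H bond. The precursor is the dibenzylbutanol A7, in which C2 is a plain benzylic methylene and only the C5 hydroxyl is free.
- Forward step: PhI(OAc)2 and I2 under visible light would form the hypoiodite. O–I homolysis gives the alkoxy radical, 1,5-hydrogen transfer moves the radical to C2, and oxidation of the benzylic radical with capture by the same oxygen closes the ring to the diacetate A6. Methanolysis would give 19.
- In favour: C2 never has to be an acyl anion or a ketone, so dithiane formation, unmasking and ketone reduction disappear, which is better redox economy than the chosen plan. The trans preference at C2 arises as in step 10, so the two are equal there. The aryl acetate makes the benzyl ring less nucleophilic than the silyl ether does, which is an advantage.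
- Against: the key step creates neither C3 nor C4, so an enantioselective synthesis of the dibenzylbutane skeleton is still needed. The two primary hydroxyls of a nearly symmetrical diol must be told apart, because the other oxygen would reach the other benzylic carbon through the same six-membered transition state and give the regioisomeric ring. Both electron-rich arenes are exposed to an electrophilic iodinating medium.
- Comparison: the saving in redox steps is offset by monoprotection and deacetylation, so step economy is about equal. The chosen plan differentiates the two termini automatically, since only one hydroxyl of 17 can form a five-membered ring with C2.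

Key step: step 7

Assumption: 17 is carried forward as the mixture of carbinol epimers that hydride reduction of 16 is expected to give, since both ionise to the same cation in step 10. Atom mapping confirms that the (5S) acetal 6 from the dextrorotatory auxiliary 4 leads, via the all-trans lactone 15, to the (2R,3S,4S) ring of 19, so no structure needs correction.

Step 1
Reactants: 1 furfural (furan-2-carbaldehyde)
Product: 3 5-hydroxyfuran-2(5H)-one (racemic lactol), via furfural endoperoxide 2 (not isolated)
Conditions: O2, hν (visible), rose bengal (4,5,6,7-tetrachloro-2',4',5',7'-tetraiodofluorescein disodium salt, cat.), MeOH, 20 °C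
Reagents that add atoms: dioxygen, O=O
Why: Dye-sensitised photo-oxygenation of a furan: singlet oxygen adds [4+2] across the ring to give endoperoxide 2, and methanol attacks its formyl group so that the formyl carbon leaves as methyl formate while the ring collapses to lactol 3. No stereocentre has to be controlled because the lactol carbon is racemic and is re-set in step 2.

Step 2
Reactants: 3 5-hydroxyfuran-2(5H)-one; 4 (+)-menthol, (1S,2R,5S)-2-isopropyl-5-methylcyclohexan-1-ol
Product: 6 (5S)-5-[(1S,2R,5S)-menthyloxy]furan-2(5H)-one, via (5R)-acetal epimer 5 (not isolated)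
Conditions: (+)-10-camphorsulfonic acid (cat.), toluene, reflux, Dean–Stark; crystallisation from petroleum ether at −20 °C; mother liquor re-equilibrated with the same acid and recycled
Reagents that add atoms: none
Why: Acid-catalysed acetalisation of the lactol through the cyclic oxocarbenium ion should give both C5 epimers; the (5S) epimer 6 is expected to crystallise in the (+)-menthyl series, while epimer 5 in the mother liquor is re-equilibrated through the same cation (crystallisation-driven epimer selection). The acetal configuration is thus fixed by crystallisation, with the auxiliary as the stereochemical reference.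

Step 3
Reactants: 7 3,4,5-trimethoxybenzaldehyde
Product: 8 2-(3,4,5-trimethoxyphenyl)-1,3-dithiane
Conditions: HS(CH2)3SH, BF3·OEt2 (cat.), CH2Cl2, 0 → 20 °C
Reagents that add atoms: propane-1,3-dithiol, SCCCS
Why: Lewis-acid-catalysed dithioacetalisation of an aromatic aldehyde; the electron-rich ring does not interfere and no stereocentre is formed.

Step 4
Reactants: 9 3-hydroxy-4,5-dimethoxybenzaldehyde
Product: 10 3,4-dimethoxy-5-[(triisopropylsilyl)oxy]benzaldehyde
Conditions: i-Pr3SiCl, imidazole, DMF, 20 °C
Reagents that add atoms: chlorotriisopropylsilane, CC(C)[Si](Cl)(C(C)C)C(C)C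
Why: Standard O-silylation of a phenol with a trialkylsilyl chloride and imidazole. The bulky triisopropylsilyl ether is chosen because it should survive organolithium, enolate, hydride and dilute acid and is removed by fluoride without touching the benzylic ether.

Step 5
Reactants: 10 3,4-dimethoxy-5-[(triisopropylsilyl)oxy]benzaldehyde
Product: 11 {3,4-dimethoxy-5-[(triisopropylsilyl)oxy]phenyl}methanol
Conditions: NaBH4, MeOH, 0 °C
Reagents that add atoms: none
Why: Borohydride reduction of an aryl aldehyde to the benzylic alcohol; the aryl silyl ether is stable under these conditions.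

Step 6
Reactants: 11 {3,4-dimethoxy-5-[(triisopropylsilyl)oxy]phenyl}methanol
Product: 12 3,4-dimethoxy-5-[(triisopropylsilyl)oxy]benzyl bromide
Conditions: CBr4, PPh3, CH2Cl2, 0 °C
Reagents that add atoms: carbon tetrabromide, BrC(Br)(Br)Br
Why: Appel bromination: bromide displaces the activated oxygen at the primary benzylic carbon under neutral conditions that spare the silyl ether. The electron-rich bromide is used promptly.

Step 7
Reactants: 8 2-(3,4,5-trimethoxyphenyl)-1,3-dithiane; 6 (5S)-5-[(1S,2R,5S)-menthyloxy]furan-2(5H)-one; 12 3,4-dimethoxy-5-[(triisopropylsilyl)oxy]benzyl bromide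
Product: 15 (3S,4S,5S)-3-{3,4-dimethoxy-5-[(triisopropylsilyl)oxy]benzyl}-5-[(1S,2R,5S)-menthyloxy]-4-[2-(3,4,5-trimethoxyphenyl)-1,3-dithian-2-yl]dihydrofuran-2(3H)-one (all-trans), via 2-lithio-2-(3,4,5-trimethoxyphenyl)-1,3-dithiane 13 (not isolated), via lithium enolate of the conjugate adduct 14 (not isolated)
Conditions: n-BuLi, THF, −78 °C; then 6, THF, −78 °C; then 12, DMPU (N,N'-dimethylpropyleneurea), −78 → −20 °C; NH4Cl aq.
Reagents that add atoms: none
Why: n-BuLi removes the C2 proton of 8 to give the sulfur- and aryl-stabilised carbanion 13, a masked 3,4,5-trimethoxybenzoyl anion. This soft nucleophile adds in 1,4 fashion to the β carbon of butenolide 6 from the face opposite the menthyloxy group on the adjacent acetal carbon, forming the C2–C3 bond (target numbering) and the lithium enolate 14. Addition of 12 with DMPU then alkylates the enolate at carbon from the face opposite the very bulky dithianyl group on the neighbouring carbon, forming the C4–benzyl bond and the all-trans lactone 15. The closest known reaction type is the tandem Michael addition–enolate alkylation of 5-alkoxybutenolides with lithiated 2-aryl-1,3-dithianes. No ring is closed in this step. The stereocentre at lactone C4 (target C3) is controlled by the acetal stereocentre of 6 through 1,2-anti induction in the nearly planar five-membered ring, and that at lactone C3 (target C4) by the newly installed dithianyl group, again 1,2-anti, so both derive from the single auxiliary-bearing carbon. The step needs conjugate over carbonyl addition, which the delocalised aryl dithiane anion and the low temperature secure, and C-alkylation without proton transfer or reversal of the addition, which the reactive benzylic bromide, the polar co-solvent and the cold mixture secure.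

Step 8
Reactants: 15 (3S,4S,5S)-3-{3,4-dimethoxy-5-[(triisopropylsilyl)oxy]benzyl}-5-[(1S,2R,5S)-menthyloxy]-4-[2-(3,4,5-trimethoxyphenyl)-1,3-dithian-2-yl]dihydrofuran-2(3H)-one
Product: 16 (3S,4S,5S)-3-{3,4-dimethoxy-5-[(triisopropylsilyl)oxy]benzyl}-5-[(1S,2R,5S)-menthyloxy]-4-(3,4,5-trimethoxybenzoyl)dihydrofuran-2(3H)-one
Conditions: PhI(OCOCF3)2, MeCN–H2O (9:1), 0 °C; NaHCO3 aq.
Reagents that add atoms: water, O
Why: Oxidative dethioacetalisation: the trivalent iodine reagent activates one sulfur, water attacks the dithiane carbon, and the dithiol unit leaves as the cyclic disulfide. The medium is not basic, so the stereocentre between the new ketone and the acetal should not epimerise, and the reaction should be fast enough at 0 °C to spare the electron-rich arenes, the silyl ether and the acyl acetal.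

Step 9
Reactants: 16 (3S,4S,5S)-3-{3,4-dimethoxy-5-[(triisopropylsilyl)oxy]benzyl}-5-[(1S,2R,5S)-menthyloxy]-4-(3,4,5-trimethoxybenzoyl)dihydrofuran-2(3H)-one
Product: 17 (2S,3S)-2-{3,4-dimethoxy-5-[(triisopropylsilyl)oxy]benzyl}-3-[hydroxy(3,4,5-trimethoxyphenyl)methyl]butane-1,4-diol (mixture of carbinol epimers)
Conditions: LiAlH4, THF, −40 → 20 °C; H2O, NaOH aq.
Reagents that add atoms: none
Why: Exhaustive hydride reduction: LiAlH4 should reduce the aryl ketone first at low temperature and then the lactone carbonyl and the acetal carbon, with loss of the auxiliary 4, to give three carbinols. The two ring stereocentres are not touched, and the new carbinol centre is deliberately left uncontrolled.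

Step 10
Reactants: 17 (2S,3S)-2-{3,4-dimethoxy-5-[(triisopropylsilyl)oxy]benzyl}-3-[hydroxy(3,4,5-trimethoxyphenyl)methyl]butane-1,4-diol
Product: 18 [(2R,3S,4S)-4-{3,4-dimethoxy-5-[(triisopropylsilyl)oxy]benzyl}-2-(3,4,5-trimethoxyphenyl)tetrahydrofuran-3-yl]methanol
Conditions: (+)-10-camphorsulfonic acid (cat.), CH2Cl2, 0 °C; Et3N quench
Reagents that add atoms: none
Why: Acid-catalysed SN1 cycloetherification: ionisation of the benzylic carbinol gives a cation stabilised by the trimethoxyphenyl ring, which is captured 5-exo by the C5 hydroxyl (the other primary hydroxyl could only form an oxetane). Both carbinol epimers converge, and C2 is set trans to the C3 hydroxymethyl group because the aryl group takes the less hindered position in a closure that is reversible under the conditions. Low temperature and an early amine quench are meant to stop the cation before it attacks the benzyl ring.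

Step 11
Reactants: 18 [(2R,3S,4S)-4-{3,4-dimethoxy-5-[(triisopropylsilyl)oxy]benzyl}-2-(3,4,5-trimethoxyphenyl)tetrahydrofuran-3-yl]methanol
Product: 19 5-{[(3S,4S,5R)-4-(hydroxymethyl)-5-(3,4,5-trimethoxyphenyl)tetrahydrofuran-3-yl]methyl}-2,3-dimethoxyphenol (target; ring stereocentres 2R,3S,4S)
Conditions: Bu4NF, THF, 0 °C; NH4Cl aq.
Reagents that add atoms: none
Why: Fluoride cleavage of the aryl silyl ether, driven by formation of the Si–F bond. The benzylic ether, the primary alcohol and the three stereocentres are inert to fluoride at 0 °C.

Compound list

1 | furfural (furan-2-carbaldehyde) | O=Cc1ccco1 | starting material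
2 | 2,3,7-trioxabicyclo[2.2.1]hept-5-ene-1-carbaldehyde (furfural endoperoxide, racemic, not isolated) | O=CC12OOC(O1)C=C2 | intermediate
3 | 5-hydroxyfuran-2(5H)-one (racemic lactol) | O=C1OC(O)C=C1 | intermediate
4 | (+)-menthol, (1S,2R,5S)-2-isopropyl-5-methylcyclohexan-1-ol | CC(C)[C@H]1CC[C@H](C)C[C@@H]1O | starting material
5 | (5R)-5-[(1S,2R,5S)-menthyloxy]furan-2(5H)-one (acetal epimer, not isolated) | O=C1O[C@@H](O[C@H]2C[C@@H](C)CC[C@@H]2C(C)C)C=C1 | intermediate
6 | (5S)-5-[(1S,2R,5S)-menthyloxy]furan-2(5H)-one | O=C1O[C@H](O[C@H]2C[C@@H](C)CC[C@@H]2C(C)C)C=C1 | intermediate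
7 | 3,4,5-trimethoxybenzaldehyde | COc1cc(C=O)cc(OC)c1OC | starting material
8 | 2-(3,4,5-trimethoxyphenyl)-1,3-dithiane | COc1cc(C2SCCCS2)cc(OC)c1OC | intermediate
9 | 3-hydroxy-4,5-dimethoxybenzaldehyde | COc1cc(C=O)cc(O)c1OC | starting material
10 | 3,4-dimethoxy-5-[(triisopropylsilyl)oxy]benzaldehyde | COc1cc(C=O)cc(O[Si](C(C)C)(C(C)C)C(C)C)c1OC | intermediate
11 | {3,4-dimethoxy-5-[(triisopropylsilyl)oxy]phenyl}methanol | COc1cc(CO)cc(O[Si](C(C)C)(C(C)C)C(C)C)c1OC | intermediate
12 | 3,4-dimethoxy-5-[(triisopropylsilyl)oxy]benzyl bromide | COc1cc(CBr)cc(O[Si](C(C)C)(C(C)C)C(C)C)c1OC | intermediate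
13 | 2-lithio-2-(3,4,5-trimethoxyphenyl)-1,3-dithiane (not isolated) | COc1cc(C2([Li])SCCCS2)cc(OC)c1OC | intermediate
14 | lithium (4S,5S)-5-[(1S,2R,5S)-menthyloxy]-4-[2-(3,4,5-trimethoxyphenyl)-1,3-dithian-2-yl]-4,5-dihydrofuran-2-olate (not isolated) | [Li]OC1=C[C@H](C2(c3cc(OC)c(OC)c(OC)c3)SCCCS2)[C@@H](O[C@H]2C[C@@H](C)CC[C@@H]2C(C)C)O1 | intermediate
15 | (3S,4S,5S)-3-{3,4-dimethoxy-5-[(triisopropylsilyl)oxy]benzyl}-5-[(1S,2R,5S)-menthyloxy]-4-[2-(3,4,5-trimethoxyphenyl)-1,3-dithian-2-yl]dihydrofuran-2(3H)-one | O=C1O[C@H](O[C@H]2C[C@@H](C)CC[C@@H]2C(C)C)[C@@H](C2(c3cc(OC)c(OC)c(OC)c3)SCCCS2)[C@@H]1Cc1cc(OC)c(OC)c(O[Si](C(C)C)(C(C)C)C(C)C)c1 | intermediate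
16 | (3S,4S,5S)-3-{3,4-dimethoxy-5-[(triisopropylsilyl)oxy]benzyl}-5-[(1S,2R,5S)-menthyloxy]-4-(3,4,5-trimethoxybenzoyl)dihydrofuran-2(3H)-one | O=C1O[C@H](O[C@H]2C[C@@H](C)CC[C@@H]2C(C)C)[C@@H](C(=O)c2cc(OC)c(OC)c(OC)c2)[C@@H]1Cc1cc(OC)c(OC)c(O[Si](C(C)C)(C(C)C)C(C)C)c1 | intermediate
17 | (2S,3S)-2-{3,4-dimethoxy-5-[(triisopropylsilyl)oxy]benzyl}-3-[hydroxy(3,4,5-trimethoxyphenyl)methyl]butane-1,4-diol (carbinol epimers) | COc1cc(C[C@H](CO)[C@@H](CO)C(O)c2cc(OC)c(OC)c(OC)c2)cc(O[Si](C(C)C)(C(C)C)C(C)C)c1OC | intermediate
18 | [(2R,3S,4S)-4-{3,4-dimethoxy-5-[(triisopropylsilyl)oxy]benzyl}-2-(3,4,5-trimethoxyphenyl)tetrahydrofuran-3-yl]methanol | COc1cc(C[C@@H]2CO[C@@H](c3cc(OC)c(OC)c(OC)c3)[C@@H]2CO)cc(O[Si](C(C)C)(C(C)C)C(C)C)c1OC | intermediate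
19 | 5-{[(3S,4S,5R)-4-(hydroxymethyl)-5-(3,4,5-trimethoxyphenyl)tetrahydrofuran-3-yl]methyl}-2,3-dimethoxyphenol | COc1cc(C[C@@H]2CO[C@@H](c3cc(OC)c(OC)c(OC)c3)[C@@H]2CO)cc(O)c1OC | target

Total step count: 11 steps. Longest linear sequence: 8 steps (steps 4, 5, 6, 7, 8, 9, 10 and 11, starting from 9).

Least certain steps

Step 7 (key step). The most likely failure is incomplete C-benzylation of the hindered enolate 14, through proton transfer or through reversal of the conjugate addition on warming; carbonyl addition of 13 is a lesser risk. Fallback: the two bond formations are separated. Setting out from 6 and 8, the enolate 14 is quenched with NH4Cl aq. at −78 °C to give the trans conjugate adduct (4S,5S)-5-[(1S,2R,5S)-menthyloxy]-4-[2-(3,4,5-trimethoxyphenyl)-1,3-dithian-2-yl]dihydrofuran-2(3H)-one F1, which is purified. Deprotonation with LiN(SiMe3)2 in THF at −78 °C and alkylation with 12 in the presence of DMPU then comes back to the route at 15. The anti selectivity should be the same because the dithianyl group imposes it.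

Step 8. The most likely failure is oxidative attack of the trivalent iodine reagent on the two electron-rich arenes, or epimerisation or β-elimination at the carbon between the new ketone and the acetal once the carbonyl is free. Fallback: the order of events is changed so that the ketone never coexists with the acyl acetal. Setting out from 15, LiAlH4 (THF, 0 °C) reduces the lactone and acetal carbons to give the dithiane diol (2S,3S)-2-{3,4-dimethoxy-5-[(triisopropylsilyl)oxy]benzyl}-3-[2-(3,4,5-trimethoxyphenyl)-1,3-dithian-2-yl]butane-1,4-diol F2, with release of 4. S-Alkylative hydrolysis (MeI, CaCO3, MeCN–H2O, 40 °C) frees the ketone, which should close at once to the cyclic hemiketal (3S,4S)-4-{3,4-dimethoxy-5-[(triisopropylsilyl)oxy]benzyl}-3-(hydroxymethyl)-2-(3,4,5-trimethoxyphenyl)tetrahydrofuran-2-ol F3. NaBH4 in MeOH reduces its open-chain tautomer and comes back to the route at 17.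

Step 9. The most likely failure is deprotonation of the carbon flanked by ketone and acetal by the basic hydride or by alkoxides before reduction is complete, leading to epimerisation of the future C3 or to opening of the acetal by elimination. Fallback: two chemoselective reductions replace the single one. Setting out from 16, NaBH4 with CeCl3·7H2O in MeOH at −40 °C reduces only the aryl ketone under non-basic conditions to the hydroxy lactone (3S,4R,5S)-3-{3,4-dimethoxy-5-[(triisopropylsilyl)oxy]benzyl}-4-[hydroxy(3,4,5-trimethoxyphenyl)methyl]-5-[(1S,2R,5S)-menthyloxy]dihydrofuran-2(3H)-one F4. LiAlH4 in THF then reduces the lactone and acetal carbons of F4 and comes back to the route at 17.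

Step 10. The most likely failure is interception of the benzylic cation by the electron-rich benzyl ring (irreversible six-membered Friedel–Crafts closure), above all if the first-formed ether re-ionises; incomplete trans selection at C2 is a second risk. Fallback: the protecting-group logic is changed so that the ring that would attack is deactivated while the cation exists. Setting out from 17, Bu4NF in THF removes the silyl group to give the tetraol (2S,3S)-2-(3-hydroxy-4,5-dimethoxybenzyl)-3-[hydroxy(3,4,5-trimethoxyphenyl)methyl]butane-1,4-diol F5. Ac2O with NaOH aq. at 0 °C acetylates the phenoxide selectively to 5-[(2S,3S)-4-hydroxy-2,3-bis(hydroxymethyl)-4-(3,4,5-trimethoxyphenyl)butyl]-2,3-dimethoxyphenyl acetate F6. The acid closure of step 10 is run on F6 to give 5-{[(3S,4S,5R)-4-(hydroxymethyl)-5-(3,4,5-trimethoxyphenyl)tetrahydrofuran-3-yl]methyl}-2,3-dimethoxyphenyl acetate F7. K2CO3 in MeOH removes the acetate and comes back to the route at 19.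

## Further compounds

F1 | step 7 | (4S,5S)-5-[(1S,2R,5S)-menthyloxy]-4-[2-(3,4,5-trimethoxyphenyl)-1,3-dithian-2-yl]dihydrofuran-2(3H)-one | O=C1O[C@H](O[C@H]2C[C@@H](C)CC[C@@H]2C(C)C)[C@@H](C2(c3cc(OC)c(OC)c(OC)c3)SCCCS2)C1
F2 | step 8 | (2S,3S)-2-{3,4-dimethoxy-5-[(triisopropylsilyl)oxy]benzyl}-3-[2-(3,4,5-trimethoxyphenyl)-1,3-dithian-2-yl]butane-1,4-diol | COc1cc(C[C@H](CO)[C@@H](CO)C2(c3cc(OC)c(OC)c(OC)c3)SCCCS2)cc(O[Si](C(C)C)(C(C)C)C(C)C)c1OC
F3 | step 8 | (3S,4S)-4-{3,4-dimethoxy-5-[(triisopropylsilyl)oxy]benzyl}-3-(hydroxymethyl)-2-(3,4,5-trimethoxyphenyl)tetrahydrofuran-2-ol (both anomers) | COc1cc(C[C@@H]2COC(O)(c3cc(OC)c(OC)c(OC)c3)[C@@H]2CO)cc(O[Si](C(C)C)(C(C)C)C(C)C)c1OC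
F4 | step 9 | (3S,4R,5S)-3-{3,4-dimethoxy-5-[(triisopropylsilyl)oxy]benzyl}-4-[hydroxy(3,4,5-trimethoxyphenyl)methyl]-5-[(1S,2R,5S)-menthyloxy]dihydrofuran-2(3H)-one (carbinol epimers) | O=C1O[C@H](O[C@H]2C[C@@H](C)CC[C@@H]2C(C)C)[C@@H](C(O)c2cc(OC)c(OC)c(OC)c2)[C@@H]1Cc1cc(OC)c(OC)c(O[Si](C(C)C)(C(C)C)C(C)C)c1
F5 | step 10 | (2S,3S)-2-(3-hydroxy-4,5-dimethoxybenzyl)-3-[hydroxy(3,4,5-trimethoxyphenyl)methyl]butane-1,4-diol (carbinol epimers) | COc1cc(C[C@H](CO)[C@@H](CO)C(O)c2cc(OC)c(OC)c(OC)c2)cc(O)c1OC
F6 | step 10 | 5-[(2S,3S)-4-hydroxy-2,3-bis(hydroxymethyl)-4-(3,4,5-trimethoxyphenyl)butyl]-2,3-dimethoxyphenyl acetate (carbinol epimers) | COc1cc(C[C@H](CO)[C@@H](CO)C(O)c2cc(OC)c(OC)c(OC)c2)cc(OC(C)=O)c1OC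
F7 | step 10 | 5-{[(3S,4S,5R)-4-(hydroxymethyl)-5-(3,4,5-trimethoxyphenyl)tetrahydrofuran-3-yl]methyl}-2,3-dimethoxyphenyl acetate | COc1cc(C[C@@H]2CO[C@@H](c3cc(OC)c(OC)c(OC)c3)[C@@H]2CO)cc(OC(C)=O)c1OC
A1 | alternative 1 | cis-fused 3-[3-(benzyloxy)-4,5-dimethoxyphenyl]-6-(3,4,5-trimethoxyphenyl)tetrahydro-1H,3H-furo[3,4-c]furan-1-one, both aryl groups exo | COc1cc([C@H]3[C@@H]2CO[C@@H](c4cc(OC)c(OC)c(OC)c4)[C@@H]2C(=O)O3)cc(OCc4ccccc4)c1OC
A2 | alternative 1 | (5R)-5-[3-(benzyloxy)-4,5-dimethoxyphenyl]furan-2(5H)-one | COc1cc([C@@H]2OC(=O)C=C2)cc(OCc2ccccc2)c1OC
A3 | alternative 1 | chloro(3,4,5-trimethoxyphenyl)methyl (trimethylsilyl)methyl ether (racemic) | COc1cc(C(Cl)OC[Si](C)(C)C)cc(OC)c1OC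
A4 | alternative 2 | tert-butyldimethylsilyl ether of the target at the phenol oxygen | COc1cc(C[C@@H]2CO[C@@H](c3cc(OC)c(OC)c(OC)c3)[C@@H]2CO)cc(O[Si](C)(C)C(C)(C)C)c1OC
A5 | alternative 2 | 2-{(S)-[(E)-3-{3-[(tert-butyldimethylsilyl)oxy]-4,5-dimethoxyphenyl}allyloxy](3,4,5-trimethoxyphenyl)methyl}oxirane (either epoxide epimer) | COc1cc(/C=C/CO[C@@H](c2cc(OC)c(OC)c(OC)c2)C2CO2)cc(O[Si](C)(C)C(C)(C)C)c1OC
A6 | alternative 3 | diacetate of the target (phenol and primary alcohol acetylated) | COc1cc(C[C@@H]2CO[C@@H](c3cc(OC)c(OC)c(OC)c3)[C@@H]2COC(C)=O)cc(OC(C)=O)c1OC
A7 | alternative 3 | dibenzylbutanol with free C5 hydroxyl, acetylated C3 hydroxymethyl and acetylated phenol | COc1cc(C[C@H](CO)[C@@H](COC(C)=O)Cc2cc(OC)c(OC)c(OC)c2)cc(OC(C)=O)c1OC
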